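A plateau of 16.2% of the starting material charged is the mean of the spring readings from 8.00 h to 20.0 h; the same readings of the midnight run, at 75 °C, give 16.9%.

all flasks: starting material 0.10 M

|  | partner | second substrate | third substrate | temperature | remark | time |
|---|---|---|---|---|---|---|
| spring | 0.050 M | 0.020 M | 0.020 M | 80 °C | the very flask that is asked about, followed so far |  |
| midnight | 0.050 M | 0.020 M | 0.020 M | 75 °C | run made earlier |  |
| flask | 0.0500 M | 0.0200 M | 0.0200 M | 80 °C |  | 20 h |

| run | time / h | target / % |
|---|---|---|
| spring | 1.50 | 9.9 |
| spring | 2.50 | 12.4 |
| spring | 4.00 | 13.2 |
| spring | 6.00 | 15.6 |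
| spring | 8.00 | 15.9 |
| spring | 12.0 | 16.7 |
| spring | 20.0 | 16.0 |
| midnight | 1.50 | 8.4 |
| midnight | 2.50 | 10.4 |
| midnight | 4.00 | 13.4 |
| midnight | 6.00 | 14.9 |
| midnight | 8.00 | 16.7 |
| midnight | 12.0 | 17.1 |
| midnight | 20.0 | 16.9 |

(scatter of a reading: 0.5 percentage points)

- zeta: at 20 h raise the temperature by 15 K, then wait 6.0 h
- gamma: at 20 h add partner, 100% of the amount charged, then wait 6.0 h
- eta: at 20 h take out 90% of the target then present, then wait 6.0 h
- beta: change nothing and wait 6.0 h more

- target taken out counts as made
- additions bring no volume worth counting

- target, in percent of the starting material first charged, at 20 h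
- which option adds most target ("none" when 2 percentage points or less is all one gets) (zeta / gamma / eta / beta / none)
- target present, with what was taken out counted in, in percent of the starting material first charged, after zeta
- target present, with what was taken out counted in, in percent of the starting material first charged, after eta

The bench rule takes partner as the limiting reagent, one per starting material, so charged [partner]/[starting material] caps the spring flask at 50.0%. The plateau lies below that cap, at about a third of it, and as a reading it puts the unconverted starting material at 83.8% if target is taken as its one product; there the rule stops working.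

The reckoning here carries the ratio as the partner yield 0.324: target formed per partner charged. It supposes that the end of partner ended the rise. On that supposition, heat, removal and waiting add nothing, so the spring flask holds 16.2% at 20 h and after zeta or eta.

A second dose of partner gives a first answer of 16 percentage points. Going round once more, the dose meets 83.8% of starting material, against a mean of 91.9% during the first rise. That factor of 0.912 leaves 15 points, more than the margin of 2 points, so this reckoning chooses gamma.

The forecast parts from this reckoning at eta and at the choice. It gave 16.4% (15.9% to 16.9%), 16% after zeta (14.8% to 17.2%), 18.7% after eta (16.4% to 20%), and chose eta: “So extra partner should do little.”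

The spring flask gives 15.7%, 15.7% after zeta and 15.7% after eta; the best option is gamma, with 17 points added.

    starting material + partner → target (k = 2.23 M⁻¹ h⁻¹, Ea = 70.0 kJ mol⁻¹)
    second substrate + partner → second product (k = 25.3 M⁻¹ h⁻¹, Ea = 81.0 kJ mol⁻¹)
    third substrate + partner → third product (k = 0.368 M⁻¹ h⁻¹, Ea = 71.0 kJ mol⁻¹)
    partner + target → over-reaction product (k = 0.426 M⁻¹ h⁻¹, Ea = 90.0 kJ mol⁻¹)
    partner → decomposed reagent (k = 0.206 h⁻¹, Ea = 123 kJ mol⁻¹)
    (constants at 80 °C)

At 20.0 h the spring flask holds 0% of its partner and 84.1% of its starting material, and the dose brings 17 points, more than the reckoned 15 points. The same partner yield is applied to the neighbour flask charged with 0.20 M of partner. The first answer is 64.8%; scaling by its mean starting material gives 47.7%, and one more round gives 53.7%. That neighbour holds 59.1% of target at 20.0 h.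

The numbers in the tables come from a simulation for an exercise; the scatter is artificial.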